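## Structural features

Compound 18 is a trans-2,3-disubstituted 2,3-dihydro-1-benzofuran: a benzo ring (C3a, C4 to C7, C7a) fused to a five-membered ring that is completed by O1, C2 and C3. C2 carries a 4-hydroxyphenyl group and C3 a secondary carboxamide. C5, the benzo carbon para to C7a and so para to O1, carries an (E)-acrylamide, and both amide nitrogens bear the same 4-guanidinobutyl chain. The only stereocentres are C2 (R) and C3 (R), which are neighbours and trans. C2 is a benzylic ether carbon next to an electron-rich aryl group and can ionise in strong acid; C3 is benzylic and α to a carbonyl group, so it epimerises in base, and a C3 carbanion can expel O1 by E1cB elimination, the more easily the better the C5 substituent stabilises the phenoxide. Other fragile points are the conjugated alkene, which rules out late hydrogenolysis, the free phenol, and the two strongly basic guanidines, which make unprotected intermediates hard to purify. The real difficulty is absolute control at C2 together with the trans relationship at C3, reached and kept without opening the dihydrofuran ring. The key step uses two features: in the open-chain form C3 lies between a ketone (the future C2) and an ester and is stereolabile, so a catalyst can fix C2 alone; and C5, being para to C7a, can hold a nitro group that activates a C7a–F bond for closure of O1–C7a and later becomes the handle for the acrylamide arm.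

## Logic of the disconnections

**18 ⇒ 17.** The four carbamate N–C bonds on the two guanidines and the phenolic O–CH2 bond are cut. The polar groups are unveiled last, so that every earlier compound is neutral and can be purified on silica. The forward step must remove Boc and the aryl benzyl ether in one acidic operation without touching the alkene, which excludes hydrogenolysis. Plain acid does not cleave an aryl benzyl ether at a useful rate, so a soft sulfur nucleophile has to be present.

**17 ⇒ 13 + two molecules of 16.** The two amide C–N bonds are cut. Both carboxyl groups take the same amine, so one operation with two equivalents of 16 serves and the two acids need not be told apart. The forward step must activate the C3 carboxyl without a tertiary amine, because an activated C3 carboxyl that is deprotonated at C3 can epimerise or open the ring.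

**16 ⇒ 14 + 15.** One guanidine C–N bond is cut. The free amino-guanidine cannot be protected on the guanidine while its primary amine stays free, so the amine partner is built from 14 and 15. The forward step must stop at monoguanylation, which an excess of 14 secures, and must be run on a scale that covers both amide bonds.

**13 ⇒ 12.** The two ester O–C(CH3)3 bonds are cut. Both acids are released by acid, not by hydroxide: saponification of a C3 ester in this ring system, with O1 para to an acrylate, invites E1cB opening between C3 and O1. For that reason the ester is tert-butyl, not methyl, in 2, 5, 8, 9 and 12, and 10 carries the same ester group. The forward step needs acid mild enough to spare the benzyl ether and the C2–O1 bond.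

**12 ⇒ 9 + 10 (through 11).** The C5–C(vinyl) bond is cut. The amino group at C5 descends directly from the nitro group of the key step, and a Heck–Matsuda coupling brings in the whole three-carbon arm without base or heat. The forward step must give the E alkene and should form 11 only in the flask, in small standing concentration, so that no diazonium salt is isolated.

**9 ⇒ 8.** The N–O bonds are exchanged for N–H. The forward reduction must leave the benzyl ether, the benzylic C2–O1 bond and the ester alone, which points to iron and away from catalytic hydrogenation.

**8 ⇒ 5 (through 6 and 7).** The O1–C7a bond and the C2–H bond are cut. This removes the ring and both stereocentres together and leaves a configurationally labile open chain. C2 becomes a ketone carbon that the hydride RuH[(R,R)-TsDPEN](p-cymene) can reduce from one face, and C3 needs no control of its own because it settles as trans after closure. The forward step demands that hydride transfer comes before any base, since the enolate oxygen of 5 would otherwise displace fluoride and give an aromatic benzofuran. It also demands the (R,R) ligand for 2R.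

**5 ⇒ 2 + 3 (through 4).** The bond between the future C3 and the ketone carbon (C2–C3 in ring numbering) is cut. Both halves are simple arenes with every substituent in place; in 2 the fluorine is ortho and the nitro group meta to the side chain, a pattern that SNAr arylation of a keto ester could not deliver. The forward step must be a C-acylation with two equivalents of base, run and quenched cold so that the product enolate does not close onto the C–F carbon; the chelated species 4 serves that purpose.

**2 ⇒ 1.** The ester O–C(CH3)3 bond is cut. The forward esterification must avoid base, because of the activated aryl fluoride.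

## Other disconnections considered

**Alternative 1:** The cut removes the whole benzo ring (C3a–C7a, C4–C5 and C6–C7). It leaves diyne A2, which has an ethynyl ether on the C2 oxygen, an ethynyl group on C3 and both stereocentres already in place, and acetylene A3. Forward, RhCl(PPh3)3 would couple the two tethered alkynes to a rhodacyclopentadiene, insert A3 and eliminate reductively, closing the dihydrofuran and benzo rings together to give A1.
- In favour: two rings and three C–C bonds form in one neutral step, which is better ring-forming power than the chosen step (one ring). C3 carries a silyloxymethyl group instead of an ester, so neither C3 epimerisation nor E1cB opening can occur during ring construction; on this point it is better than the chosen plan, which closes the ring in base with an enolisable ester at C3.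
- Against: the step creates no stereocentre, so C2 and C3 of A2 need a separate asymmetric sequence, whereas the chosen step sets C2 by catalysis and C3 by equilibration. A secondary benzylic ethynyl ether such as A2 is prone to thermal retro-ene fragmentation and needs strongly basic conditions to make. A3 is a flammable gas, and cross-cyclotrimerisation must outrun oligomerisation of A2. A1 has neither a C5 handle nor the C3 carboxyl, so C5 halogenation (competing with the equally electron-rich tert-butoxyphenyl ring), desilylation and a two-stage alcohol oxidation would have to follow.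
- Comparison: mechanistically sound, though the better-established form of this reaction uses nitrogen tethers and not ynol ethers. On step economy it is judged clearly longer, both before and after the key step.

**Alternative 2:** The cut is at C2–C3 and C2–O1. C2 with its aryl group comes from the ylide of chiral benzylic sulfonium salt A6; C3, the benzo ring and O1 come from the ortho-quinone methide released from A5. Forward, CsF would desilylate A5, the phenoxide would expel bromide, the ylide (Cs2CO3) would add to the exocyclic carbon to form C2–C3, and the phenoxide would displace the sulfide at C2 to form C2–O1, giving A4.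
- In favour: it is the most convergent of the four plans; two bonds, the ring and both stereocentres arise in one step. Trans selectivity is built into the mechanism (anti betaine, then SN2 with inversion at C2). A4 carries a C5 bromide that enters a standard Heck reaction directly, so nitro reduction and diazonium chemistry are not needed. On the C5 handle and on convergence it is better than the chosen plan, and the total could be one or two steps shorter.
- Against: absolute configuration would rest on a stoichiometric chiral sulfide and a semi-stabilised benzyl ylide attacking a very electrophilic, ester-substituted quinone methide. Dimerisation of the quinone methide and reversible betaine formation make the level of induction hard to predict, whereas the chosen plan sets C2 by a catalytic aryl ketone reduction of a well-understood kind. The aryl acetate of A6 is unlikely to persist beside CsF, Cs2CO3 and a phenoxide, so the protecting group would have to change. The methyl ester at C3 of A4 brings back the saponification problem. A5 and A6 each need several steps.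
- Comparison: equal or better on convergence and step count, weaker on the reliability of enantiocontrol, which decides the matter for a single-enantiomer target.

**Alternative 3:** The cut is at C7a–O1 and C3–C3a. The benzo ring arrives as the unsubstituted aryne released from A9 by CsF; O1, C2 and C3 come from vinyl epoxide A8. Forward, Pd(PPh3)4 would ionise A8 to an alkoxide and π-allylpalladium zwitterion, the alkoxide would add to the aryne (C7a–O1), and the resulting aryl carbanion would attack the inner allyl carbon (C3–C3a) to give A7.
- In favour: A8 is accessible as a single enantiomer by established epoxidation chemistry. The C2–O bond is never broken, so on C2 fidelity it is the equal of the chosen plan, whose ring closure likewise leaves C2–O intact. C3 is not acidic at any point of the ring construction, which is better than the chosen plan. The vinyl group is a masked carboxyl.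
- Against: the aryl carbanion can attack either allyl terminus, and attack at the outer carbon would give a seven-membered ring. The C3 configuration depends on whether C–C formation is outer-sphere (net retention, assumed in choosing trans-A8) or goes through palladium, and π–σ–π isomerisation of the allyl unit can erode it; the trans relationship is therefore less secure than under the thermodynamic control of the chosen plan. The aryl pivalate is exposed to an alkoxide. The aryne from A9 brings no C5 substituent and a substituted aryne would add with poor regiocontrol, so C5 must be halogenated afterwards; the prospect is better than in alternative 1 because the pivaloyloxyphenyl ring is deactivated. The vinyl group must be cleaved oxidatively to the acid in two operations before the acrylate alkene is introduced.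
- Comparison: step economy is judged equal to or slightly worse than the chosen plan, and the three-component union is the least precedented of the four key steps.

Key step: step 3

**Assumptions (remarks on the chemistry)**
- 18 is drawn and listed as the neutral bis-guanidine; it would be isolated as its bis(trifluoroacetate).
- The facial sense of RuCl[(R,R)-TsDPEN](p-cymene) is taken from simple aryl alkyl ketones (aryl group towards the η6-arene). If 5 should respond in the opposite sense, the (S,S) complex would be used with no other change.
- 3 and 15 are taken as purchased reagents.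
- Step 8 consumes two molecules of 16 for each molecule of 13; the second one is entered on the line of atom-donating reagents of that step.

## Route

**Step 1**
Reactants: 1 2-(2-fluoro-5-nitrophenyl)acetic acid
Product: 2 tert-butyl 2-(2-fluoro-5-nitrophenyl)acetate
Conditions: Cl3CC(=NH)Ot-Bu, BF3·OEt2 (cat.), CH2Cl2/cyclohexane, 25 °C
Reagents that add atoms: tert-butyl 2,2,2-trichloroacetimidate, CC(C)(C)OC(=N)C(Cl)(Cl)Cl
Why: Esterification with a tert-butyl trichloroacetimidate: the protonated imidate passes a tert-butyl cation to the carboxyl group and leaves as the neutral amide; the nitro group and the aryl fluoride are inert, and no base is present that could start fluoride displacement.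

**Step 2**
Reactants: 2 tert-butyl 2-(2-fluoro-5-nitrophenyl)acetate, 3 4-(benzyloxy)benzoyl chloride
Product: 5 tert-butyl 3-[4-(benzyloxy)phenyl]-2-(2-fluoro-5-nitrophenyl)-3-oxopropanoate (racemic), via bromomagnesium enolate 4 (not isolated)
Conditions: LiN(SiMe3)2 (2.1 equiv), THF, −78 °C; MgBr2·OEt2; 3, −78 °C; AcOH, −78 °C
Reagents that add atoms: none
Why: Crossed Claisen-type C-acylation of an ester enolate by an acid chloride; the magnesium counter-ion favours C- over O-acylation, and the second equivalent of base stores the more acidic product as a magnesium chelate whose enolate oxygen is bound to the metal and, at −78 °C, should not attack the C–F carbon. The cold acidic quench releases 5 without exposing its free enolate to warmer conditions.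

**Step 3**
Reactants: 5 tert-butyl 3-[4-(benzyloxy)phenyl]-2-(2-fluoro-5-nitrophenyl)-3-oxopropanoate
Product: 8 tert-butyl (2R,3R)-2-[4-(benzyloxy)phenyl]-5-nitro-2,3-dihydro-1-benzofuran-3-carboxylate (trans), via (3R)-hydroxy ester 6 (not isolated), via cis-dihydrobenzofuran epimer 7 (not isolated)
Conditions: RuCl[(R,R)-TsDPEN](p-cymene) (2 mol %), HCO2H/Et3N (5:2), DMF, 30 °C; then K2CO3, DMF, 0 → 25 °C
Reagents that add atoms: none
Why: In the acidic HCO2H/Et3N (5:2) medium, compound 5 racemises through its enol far faster than it is reduced, while the 18-electron hydride RuH[(R,R)-TsDPEN](p-cymene), formed from the chloride precatalyst and formate with loss of CO2, transfers hydride and proton to the aryl ketone in a concerted outer-sphere six-membered transition state. The closest known reaction types are the dynamic kinetic asymmetric transfer hydrogenation of α-substituted β-keto esters and the intramolecular SNAr etherification of nitro-activated aryl fluorides; here the two are run in one flask. C2 is controlled by the catalyst: with the (R,R) ligand the CH/π contact between the p-cymene ring and the 4-benzyloxyphenyl group should place hydride on the face that gives the R carbinol, and rapid racemisation lets every molecule react through the matched C3 epimer. When the ketone is consumed, K2CO3 neutralises the formic acid and generates the C2 alkoxide of 6, which adds to C7a, para to the nitro group, to give a Meisenheimer complex that expels fluoride; the dihydrofuran ring thus closes by a 5-exo-trig addition–elimination in which the C2–O bond is not touched, so C2 keeps its configuration. C3 is under thermodynamic control: (2R,3R)-6 closes directly to 8, (2S,3R)-6 closes to 7, and 7 epimerises through its ester enolate under the carbonate to the less crowded trans ester 8. The selectivity that the step needs is one of order, reduction before O-arylation: the enol oxygen of 5 could itself displace fluoride to give an achiral benzofuran, and the acidic formate buffer, which keeps the enolate concentration negligible, together with the late addition of carbonate, secures it. Opening of the ring from the C3 enolate would be the reverse of a 5-endo-trig closure, with the C2–O1 bond orthogonal to the enolate π system, so epimerisation should outrun elimination at 25 °C, and the tert-butyl ester excludes acyl transfer in the carbonate medium.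

**Step 4**
Reactants: 8 tert-butyl (2R,3R)-2-[4-(benzyloxy)phenyl]-5-nitro-2,3-dihydro-1-benzofuran-3-carboxylate
Product: 9 tert-butyl (2R,3R)-5-amino-2-[4-(benzyloxy)phenyl]-2,3-dihydro-1-benzofuran-3-carboxylate
Conditions: Fe, NH4Cl, EtOH/H2O, 70 °C
Reagents that add atoms: none
Why: Béchamp-type reduction of the nitro group by electron transfer from iron through the nitroso and hydroxylamine stages in a near-neutral medium; the benzyl ether, the benzylic C2–O1 bond and the tert-butyl ester, which catalytic hydrogenation would endanger, are not touched. Once C5 bears an amino group, O1 is a poor leaving group and ring opening is no longer a concern.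

**Step 5**
Reactants: 9 tert-butyl (2R,3R)-5-amino-2-[4-(benzyloxy)phenyl]-2,3-dihydro-1-benzofuran-3-carboxylate, 10 tert-butyl prop-2-enoate
Product: 12 tert-butyl (2R,3R)-2-[4-(benzyloxy)phenyl]-5-[(E)-3-tert-butoxy-3-oxoprop-1-en-1-yl]-2,3-dihydro-1-benzofuran-3-carboxylate, via arenediazonium methanesulfonate 11 (not isolated)
Conditions: t-BuONO, MeSO3H (0.2 equiv), Pd(OAc)2 (5 mol %), MeOH/MeCN, 25 °C
Reagents that add atoms: none
Why: Heck–Matsuda reaction run from the aniline: t-BuONO and the acid convert 9 into 11, zerovalent palladium (formed from Pd(OAc)2 in the alcohol and olefin medium) inserts into the C5–N bond with loss of N2, the cationic arylpalladium species adds syn across 10 with the aryl group at the β-carbon, and syn β-hydride elimination gives the E alkene. The proton set free re-enters the diazotisation, so 11 never accumulates; no base and no heating are involved, so the C3 ester, both stereocentres and the benzyl ether are not at risk.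

**Step 6**
Reactants: 12 tert-butyl (2R,3R)-2-[4-(benzyloxy)phenyl]-5-[(E)-3-tert-butoxy-3-oxoprop-1-en-1-yl]-2,3-dihydro-1-benzofuran-3-carboxylate
Product: 13 (2R,3R)-2-[4-(benzyloxy)phenyl]-5-[(E)-2-carboxyethenyl]-2,3-dihydro-1-benzofuran-3-carboxylic acid
Conditions: TFA/CH2Cl2 (1:3), 0 → 25 °C
Reagents that add atoms: none
Why: Acidolysis of both tert-butyl esters by alkyl–oxygen cleavage, the tert-butyl cation leaving as 2-methylpropene; without base C3 cannot be deprotonated, which avoids the E1cB ring opening that hydroxide would invite in a ring whose O1 is para to an acrylate. The aryl benzyl ether should survive dilute acid in the absence of a soft nucleophile, and the electron-withdrawing C3 carboxyl disfavours ionisation at C2.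

**Step 7**
Reactants: 14 butane-1,4-diamine, 15 N,N'-bis(tert-butoxycarbonyl)-1H-pyrazole-1-carboxamidine
Product: 16 N-(4-aminobutyl)-N',N''-bis(tert-butoxycarbonyl)guanidine
Conditions: 14 (4 equiv), CH2Cl2, 0 → 25 °C
Reagents that add atoms: none
Why: Guanylation by amidine transfer: the amine adds to the electron-poor carboxamidine carbon and pyrazole leaves; the excess of the symmetrical diamine keeps the reaction at monoguanylation and is washed out with water. The step is run on a scale that supplies rather more than two equivalents of 16 for step 8.

**Step 8**
Reactants: 13 (2R,3R)-2-[4-(benzyloxy)phenyl]-5-[(E)-2-carboxyethenyl]-2,3-dihydro-1-benzofuran-3-carboxylic acid, 16 N-(4-aminobutyl)-N',N''-bis(tert-butoxycarbonyl)guanidine (2.3 equiv in all, of which two are incorporated)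
Product: 17 (2R,3R)-2-[4-(benzyloxy)phenyl]-N-{4-[N',N''-bis(tert-butoxycarbonyl)guanidino]butyl}-5-[(E)-3-({4-[N',N''-bis(tert-butoxycarbonyl)guanidino]butyl}amino)-3-oxoprop-1-en-1-yl]-2,3-dihydro-1-benzofuran-3-carboxamide
Conditions: 16 (2.3 equiv), EDC·HCl (2.4 equiv), Oxyma (2.4 equiv), DMF/CH2Cl2, 0 → 25 °C
Reagents that add atoms: second equivalent of 16, N-(4-aminobutyl)-N',N''-bis(tert-butoxycarbonyl)guanidine, NCCCCNC(=NC(=O)OC(C)(C)C)NC(=O)OC(C)(C)C
Why: Carbodiimide amidation: each of the two carboxyl groups of 13 is converted into its Oxyma active ester and aminolysed by the primary amine of one molecule of 16, so that two molecules of 16 are built in and both amide bonds form in one operation with loss of two molecules of water to the carbodiimide. No tertiary amine is added, which keeps the activated C3 carboxyl from being enolised, and the acylated guanidine nitrogens of 16 are not nucleophilic; Oxyma is chosen over benzotriazole additives for safety.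

**Step 9**
Reactants: 17 (2R,3R)-2-[4-(benzyloxy)phenyl]-N-{4-[N',N''-bis(tert-butoxycarbonyl)guanidino]butyl}-5-[(E)-3-({4-[N',N''-bis(tert-butoxycarbonyl)guanidino]butyl}amino)-3-oxoprop-1-en-1-yl]-2,3-dihydro-1-benzofuran-3-carboxamide
Product: 18 (2R,3R)-N-(4-guanidinobutyl)-5-{(E)-3-[(4-guanidinobutyl)amino]-3-oxoprop-1-en-1-yl}-2-(4-hydroxyphenyl)-2,3-dihydro-1-benzofuran-3-carboxamide (CNP0497893.1)
Conditions: TFA/PhSMe (10:1), 0 → 25 °C; Et2O precipitation; reversed-phase HPLC
Reagents that add atoms: none
Why: Global acidolysis: the four Boc carbamates fragment to 2-methylpropene and CO2, and the protonated aryl benzyl ether is dealkylated by SN2-type attack of the sulfur of thioanisole on the benzylic CH2 (push–pull debenzylation), which also keeps benzyl and tert-butyl cations off the phenol ring. The alkene, the amides and the two stereocentres should not be affected, and the guanidines emerge protonated, so 18 is collected as its bis(trifluoroacetate).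

## Compound list

1 | 2-(2-fluoro-5-nitrophenyl)acetic acid | OC(=O)Cc1cc([N+](=O)[O-])ccc1F | starting material
2 | tert-butyl 2-(2-fluoro-5-nitrophenyl)acetate | CC(C)(C)OC(=O)Cc1cc([N+](=O)[O-])ccc1F | intermediate
3 | 4-(benzyloxy)benzoyl chloride | O=C(Cl)c1ccc(OCc2ccccc2)cc1 | starting material
4 | bromomagnesium enolate of tert-butyl 2-(2-fluoro-5-nitrophenyl)acetate | CC(C)(C)OC(O[Mg]Br)=Cc1cc([N+](=O)[O-])ccc1F | intermediate
5 | tert-butyl 3-[4-(benzyloxy)phenyl]-2-(2-fluoro-5-nitrophenyl)-3-oxopropanoate (racemic) | CC(C)(C)OC(=O)C(C(=O)c1ccc(OCc2ccccc2)cc1)c1cc([N+](=O)[O-])ccc1F | intermediate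
6 | tert-butyl (3R)-3-[4-(benzyloxy)phenyl]-2-(2-fluoro-5-nitrophenyl)-3-hydroxypropanoate (both C2 epimers) | CC(C)(C)OC(=O)C([C@@H](O)c1ccc(OCc2ccccc2)cc1)c1cc([N+](=O)[O-])ccc1F | intermediate
7 | tert-butyl (2R,3S)-2-[4-(benzyloxy)phenyl]-5-nitro-2,3-dihydro-1-benzofuran-3-carboxylate (cis) | O=[N+]([O-])c1ccc2c(c1)[C@H](C(=O)OC(C)(C)C)[C@H](c1ccc(OCc3ccccc3)cc1)O2 | intermediate
8 | tert-butyl (2R,3R)-2-[4-(benzyloxy)phenyl]-5-nitro-2,3-dihydro-1-benzofuran-3-carboxylate (trans) | O=[N+]([O-])c1ccc2c(c1)[C@@H](C(=O)OC(C)(C)C)[C@H](c1ccc(OCc3ccccc3)cc1)O2 | intermediate
9 | tert-butyl (2R,3R)-5-amino-2-[4-(benzyloxy)phenyl]-2,3-dihydro-1-benzofuran-3-carboxylate | Nc1ccc2c(c1)[C@@H](C(=O)OC(C)(C)C)[C@H](c1ccc(OCc3ccccc3)cc1)O2 | intermediate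
10 | tert-butyl prop-2-enoate | C=CC(=O)OC(C)(C)C | starting material
11 | (2R,3R)-2-[4-(benzyloxy)phenyl]-3-(tert-butoxycarbonyl)-2,3-dihydro-1-benzofuran-5-diazonium methanesulfonate | N#[N+]c1ccc2c(c1)[C@@H](C(=O)OC(C)(C)C)[C@H](c1ccc(OCc3ccccc3)cc1)O2.CS(=O)(=O)[O-] | intermediate
12 | tert-butyl (2R,3R)-2-[4-(benzyloxy)phenyl]-5-[(E)-3-tert-butoxy-3-oxoprop-1-en-1-yl]-2,3-dihydro-1-benzofuran-3-carboxylate | CC(C)(C)OC(=O)/C=C/c1ccc2c(c1)[C@@H](C(=O)OC(C)(C)C)[C@H](c1ccc(OCc3ccccc3)cc1)O2 | intermediate
13 | (2R,3R)-2-[4-(benzyloxy)phenyl]-5-[(E)-2-carboxyethenyl]-2,3-dihydro-1-benzofuran-3-carboxylic acid | OC(=O)/C=C/c1ccc2c(c1)[C@@H](C(=O)O)[C@H](c1ccc(OCc3ccccc3)cc1)O2 | intermediate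
14 | butane-1,4-diamine | NCCCCN | starting material
15 | N,N'-bis(tert-butoxycarbonyl)-1H-pyrazole-1-carboxamidine | CC(C)(C)OC(=O)NC(=NC(=O)OC(C)(C)C)n1cccn1 | starting material
16 | N-(4-aminobutyl)-N',N''-bis(tert-butoxycarbonyl)guanidine | NCCCCNC(=NC(=O)OC(C)(C)C)NC(=O)OC(C)(C)C | intermediate
17 | (2R,3R)-2-[4-(benzyloxy)phenyl]-N-{4-[N',N''-bis(tert-butoxycarbonyl)guanidino]butyl}-5-[(E)-3-({4-[N',N''-bis(tert-butoxycarbonyl)guanidino]butyl}amino)-3-oxoprop-1-en-1-yl]-2,3-dihydro-1-benzofuran-3-carboxamide | CC(C)(C)OC(=O)NC(=NC(=O)OC(C)(C)C)NCCCCNC(=O)/C=C/c1ccc2c(c1)[C@@H](C(=O)NCCCCNC(=NC(=O)OC(C)(C)C)NC(=O)OC(C)(C)C)[C@H](c1ccc(OCc3ccccc3)cc1)O2 | intermediate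
18 | (2R,3R)-N-(4-guanidinobutyl)-5-{(E)-3-[(4-guanidinobutyl)amino]-3-oxoprop-1-en-1-yl}-2-(4-hydroxyphenyl)-2,3-dihydro-1-benzofuran-3-carboxamide (CNP0497893.1) | NC(N)=NCCCCNC(=O)/C=C/c1ccc2c(c1)[C@@H](C(=O)NCCCCN=C(N)N)[C@H](c1ccc(O)cc1)O2 | target

## Step count and least certain steps

Total step count: 9. Longest linear sequence: 8 steps (1 → 2 → 5 → 8 → 9 → 12 → 13 → 17 → 18); step 7 is a one-step side branch.

**Step 3 (key step).** Four processes could defeat it:
- premature O-arylation of the enol form before reduction, which would erase C2 as a stereocentre;
- slow or poorly face-selective hydride transfer, because the substrate rests largely as a hydrogen-bonded enol and the ketone carries an electron-rich aryl group;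
- retro-aldol fragmentation of the alkoxide under carbonate, which would racemise C2 before the ring closes;
- β-elimination of the nitrophenoxide from the C3 enolate during the cis-to-trans epimerisation.

Fallback: an auxiliary-controlled Evans syn aldol reaction sets both centres, so no reduction and no epimerisation are needed. It sets out from 1. The mixed pivalic anhydride of 1 (t-BuCOCl, Et3N, THF) would acylate purchased (4R)-4-benzyl-1,3-oxazolidin-2-one F1 in the presence of LiCl to give (4R)-4-benzyl-3-[2-(2-fluoro-5-nitrophenyl)acetyl]-1,3-oxazolidin-2-one F2. Its Z boron enolate (Bu2BOTf, i-Pr2NEt, CH2Cl2, −78 °C) should add to purchased 4-(benzyloxy)benzaldehyde F3 through a chair transition state to give the syn adduct (4R)-4-benzyl-3-[(2R,3R)-3-[4-(benzyloxy)phenyl]-2-(2-fluoro-5-nitrophenyl)-3-hydroxypropanoyl]-1,3-oxazolidin-2-one F4. LiOH/H2O2 at 0 °C should release (2R,3R)-3-[4-(benzyloxy)phenyl]-2-(2-fluoro-5-nitrophenyl)-3-hydroxypropanoic acid F5. tert-Butyl trichloroacetimidate should convert it into tert-butyl (2R,3R)-3-[4-(benzyloxy)phenyl]-2-(2-fluoro-5-nitrophenyl)-3-hydroxypropanoate F6, a single epimer of 6, which with K2CO3 in DMF should close directly to the trans ring. The fallback comes back to the route at 8.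

**Step 2.** On warming, the product enolate could cyclise onto the C–F carbon; O-acylation and self-condensation of the nitroaryl enolate by intermolecular fluoride displacement are the other risks. Fallback: carbonyl addition followed by oxidation in place of acylation, so that no β-keto ester enolate is ever present. It sets out from 2. The lithium enolate (LiN(SiMe3)2, one equivalent, THF, −78 °C) would add to 4-(benzyloxy)benzaldehyde F3 and be quenched cold to give tert-butyl 3-[4-(benzyloxy)phenyl]-2-(2-fluoro-5-nitrophenyl)-3-hydroxypropanoate F7 as a racemic mixture of diastereomers. Oxidation with IBX in EtOAc at 75 °C, a neutral method suited to β-hydroxy carbonyl compounds, should return to the route at 5.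

**Step 5.** With only catalytic acid, the diazonium ion could be reduced by the solvent or could couple with unreacted aniline to a triazene, and palladium could precipitate before turnover. Fallback: a halide handle and a conventional Heck reaction. It sets out from 9. Stoichiometric diazotisation (t-BuONO, MeSO3H, MeCN, 0 °C) gives 11, and KI added to the same flask should give tert-butyl (2R,3R)-2-[4-(benzyloxy)phenyl]-5-iodo-2,3-dihydro-1-benzofuran-3-carboxylate F8 by a Sandmeyer-type iodination that needs no copper. Mizoroki–Heck coupling of F8 with 10 (Pd(OAc)2, P(o-tol)3, Et3N, MeCN, 70 °C) comes back to the route at 12.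

**Step 8.** Aminolysis at the hindered, α-branched C3 active ester may be slow, which would let rearrangement to the N-acylurea and deprotonation at C3 (epimerisation or ring opening) compete, and the reaction could stall at the mono-amide of the acrylic acid; 16 may also degrade on storage through attack of its own amine on the acylated guanidine. Fallback: an isolated active ester and the unprotected amine, whose guanidinium protects itself. It sets out from 13. EDC·HCl and N-hydroxysuccinimide (two equivalents each) should give the bis(2,5-dioxopyrrolidin-1-yl) ester of 13 F9. Acylation of purchased agmatine sulfate F10 (two equivalents and a slight excess) in dioxane and aqueous NaHCO3, where only the primary amine is nucleophilic, should give the O-benzyl ether of 18 F11. TFA/thioanisole as in step 9 then comes back to the route at 18.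

**Step 9.** Benzyl ether cleavage may be slow and force long exposure to strong acid, during which the benzylic C2–O1 bond can ionise (epimerisation at C2 or ring opening) and the phenol ring can be alkylated. Fallback: remove the benzyl group earlier with a Lewis acid at low temperature, so that the last step is Boc removal only. It sets out from 13. BCl3 with pentamethylbenzene in CH2Cl2 at −78 °C should give (2R,3R)-5-[(E)-2-carboxyethenyl]-2-(4-hydroxyphenyl)-2,3-dihydro-1-benzofuran-3-carboxylic acid F12. Coupling with two equivalents of 16 as in step 8 (a free phenol is tolerated; any aryl ester formed is cleaved by the excess amine) should give the tetra-Boc phenol bis-amide F13. Brief treatment with TFA/CH2Cl2 at 0 °C comes back to the route at 18.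

## Further compounds

F1 | step 3 | (4R)-4-benzyl-1,3-oxazolidin-2-one (purchased) | O=C1N[C@H](Cc2ccccc2)CO1
F2 | step 3 | (4R)-4-benzyl-3-[2-(2-fluoro-5-nitrophenyl)acetyl]-1,3-oxazolidin-2-one | O=C(Cc1cc([N+](=O)[O-])ccc1F)N1C(=O)OC[C@H]1Cc1ccccc1
F3 | step 3 | 4-(benzyloxy)benzaldehyde (purchased) | O=Cc1ccc(OCc2ccccc2)cc1
F4 | step 3 | (4R)-4-benzyl-3-[(2R,3R)-3-[4-(benzyloxy)phenyl]-2-(2-fluoro-5-nitrophenyl)-3-hydroxypropanoyl]-1,3-oxazolidin-2-one | O=C([C@@H]([C@@H](O)c1ccc(OCc2ccccc2)cc1)c1cc([N+](=O)[O-])ccc1F)N1C(=O)OC[C@H]1Cc1ccccc1
F5 | step 3 | (2R,3R)-3-[4-(benzyloxy)phenyl]-2-(2-fluoro-5-nitrophenyl)-3-hydroxypropanoic acid | OC(=O)[C@@H]([C@@H](O)c1ccc(OCc2ccccc2)cc1)c1cc([N+](=O)[O-])ccc1F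
F6 | step 3 | tert-butyl (2R,3R)-3-[4-(benzyloxy)phenyl]-2-(2-fluoro-5-nitrophenyl)-3-hydroxypropanoate | CC(C)(C)OC(=O)[C@@H]([C@@H](O)c1ccc(OCc2ccccc2)cc1)c1cc([N+](=O)[O-])ccc1F
F7 | step 2 | tert-butyl 3-[4-(benzyloxy)phenyl]-2-(2-fluoro-5-nitrophenyl)-3-hydroxypropanoate (racemic, both diastereomers) | CC(C)(C)OC(=O)C(C(O)c1ccc(OCc2ccccc2)cc1)c1cc([N+](=O)[O-])ccc1F
F8 | step 5 | tert-butyl (2R,3R)-2-[4-(benzyloxy)phenyl]-5-iodo-2,3-dihydro-1-benzofuran-3-carboxylate | Ic1ccc2c(c1)[C@@H](C(=O)OC(C)(C)C)[C@H](c1ccc(OCc3ccccc3)cc1)O2
F9 | step 8 | 2,5-dioxopyrrolidin-1-yl (2R,3R)-2-[4-(benzyloxy)phenyl]-5-{(E)-3-[(2,5-dioxopyrrolidin-1-yl)oxy]-3-oxoprop-1-en-1-yl}-2,3-dihydro-1-benzofuran-3-carboxylate | O=C1CCC(=O)N1OC(=O)/C=C/c1ccc2c(c1)[C@@H](C(=O)ON1C(=O)CCC1=O)[C@H](c1ccc(OCc3ccccc3)cc1)O2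
F10 | step 8 | agmatine sulfate (purchased) | NCCCCN=C(N)N.OS(=O)(=O)O
F11 | step 8 | (2R,3R)-2-[4-(benzyloxy)phenyl]-N-(4-guanidinobutyl)-5-{(E)-3-[(4-guanidinobutyl)amino]-3-oxoprop-1-en-1-yl}-2,3-dihydro-1-benzofuran-3-carboxamide | NC(N)=NCCCCNC(=O)/C=C/c1ccc2c(c1)[C@@H](C(=O)NCCCCN=C(N)N)[C@H](c1ccc(OCc3ccccc3)cc1)O2
F12 | step 9 | (2R,3R)-5-[(E)-2-carboxyethenyl]-2-(4-hydroxyphenyl)-2,3-dihydro-1-benzofuran-3-carboxylic acid | OC(=O)/C=C/c1ccc2c(c1)[C@@H](C(=O)O)[C@H](c1ccc(O)cc1)O2
F13 | step 9 | (2R,3R)-N-{4-[N',N''-bis(tert-butoxycarbonyl)guanidino]butyl}-5-[(E)-3-({4-[N',N''-bis(tert-butoxycarbonyl)guanidino]butyl}amino)-3-oxoprop-1-en-1-yl]-2-(4-hydroxyphenyl)-2,3-dihydro-1-benzofuran-3-carboxamide | CC(C)(C)OC(=O)NC(=NC(=O)OC(C)(C)C)NCCCCNC(=O)/C=C/c1ccc2c(c1)[C@@H](C(=O)NCCCCNC(=NC(=O)OC(C)(C)C)NC(=O)OC(C)(C)C)[C@H](c1ccc(O)cc1)O2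
A1 | alternative 1 | (2R,3S)-2-(4-tert-butoxyphenyl)-3-[(tert-butyldimethylsilyloxy)methyl]-2,3-dihydro-1-benzofuran | c1ccc2c(c1)[C@@H](CO[Si](C)(C)C(C)(C)C)[C@H](c1ccc(OC(C)(C)C)cc1)O2
A2 | alternative 1 | tert-butyl{[(2S,3R)-3-(4-tert-butoxyphenyl)-2-ethynyl-3-(ethynyloxy)propyl]oxy}dimethylsilane | C#C[C@@H](CO[Si](C)(C)C(C)(C)C)[C@H](c1ccc(OC(C)(C)C)cc1)OC#C
A3 | alternative 1 | acetylene | C#C
A4 | alternative 2 | methyl (2R,3R)-2-(4-acetoxyphenyl)-5-bromo-2,3-dihydro-1-benzofuran-3-carboxylate | Brc1ccc2c(c1)[C@@H](C(=O)OC)[C@H](c1ccc(OC(C)=O)cc1)O2
A5 | alternative 2 | methyl 2-bromo-2-[5-bromo-2-(tert-butyldimethylsilyloxy)phenyl]acetate (racemic) | COC(=O)C(Br)c1cc(Br)ccc1O[Si](C)(C)C(C)(C)C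
A6 | alternative 2 | (2R,5R)-1-(4-acetoxybenzyl)-2,5-dimethylthiolan-1-ium bromide (configuration shown for definiteness) | CC(=O)Oc1ccc(C[S+]2[C@H](C)CC[C@H]2C)cc1.[Br-]
A7 | alternative 3 | 4-[(2R,3R)-3-ethenyl-2,3-dihydro-1-benzofuran-2-yl]phenyl 2,2-dimethylpropanoate | c1ccc2c(c1)[C@@H](C=C)[C@H](c1ccc(OC(=O)C(C)(C)C)cc1)O2
A8 | alternative 3 | 4-[(2S,3S)-3-ethenyloxiran-2-yl]phenyl 2,2-dimethylpropanoate | C=C[C@@H]1O[C@H]1c1ccc(OC(=O)C(C)(C)C)cc1
A9 | alternative 3 | 2-(trimethylsilyl)phenyl trifluoromethanesulfonate | C[Si](C)(C)c1ccccc1OS(=O)(=O)C(F)(F)F
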